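## Retrosynthetic overview

1. Target 23 ⇐ γ-lactone 16 by twofold α-methylenation (C-11, C-4), tiglate ester at O-8 and late release of the C-15 acid; the C-6/C-7 γ-lactone is the last ring formed.
2. 16 ⇐ bicyclic keto δ-lactone 8: ketone → axial 8β-silyl ether; the δ-lactone is opened so that its carbonyl becomes the C-15 acid and its O–CH2 carbon (C-1) the vinyl group.
3. 8 ⇐ meso cyclobutanone 7: a rhodium catalyst cuts one enantiotopic C(=O)–C bond (C-8–C-5) and inserts the tethered olefin C-9=C-10, a (4+2) ring expansion that forms the cyclohexanone and the temporary δ-lactone together.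
4. 7 ⇐ (2+2) cycloaddition of a ketene with a silyl enol ether, both C4 pieces of the succinate family. Ring order: cyclobutanone, then cyclohexanone + δ-lactone, then γ-lactone.
5. Enabling feature: ring atoms C-5, C-6, C-7, C-8 carry oxygen at C-6 and C-8 and two identical CH2–CO2 arms (C-4/C-15 on C-5, C-11/C-12 on C-7), both trans to O-6. This is a meso 3-oxycyclobutanone with C-8 as carbonyl. The C-15 carboxyl (on C-5) and C-1 (on C-10) are trans-vicinal, so an allyl-type ester between them delivers the olefin and later leaves the free acid and the vinyl group.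

Key step: step 4

Remark on locants: elemane numbering is used. Ring: C-5 (CH bearing C-4(=C-3)–C-15), C-6 (O–CH), C-7 (CH bearing C-11(=C-13)–C-12), C-8 (CH–O), C-9 (CH2), C-10 (quaternary; CH3 = C-14; vinyl = C-1=C-2). β is the face of the C-10 methyl group, α the opposite face.

Remark (assumption): which antipode of the ligand makes the catalyst cut the C-8–C-5 bond of the drawn enantiomer is to be fixed in a first run; (R) is written for definiteness.

## Route

Step 1
Reactants: 1 methyl 4-oxobutanoate
Product: 2 methyl 4-(triethylsilyloxy)but-3-enoate (E/Z mixture)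
Conditions: Et3SiOTf, Et3N, CH2Cl2, −78 → 0 °C
Reagents that add atoms: triethylsilyl trifluoromethanesulfonate, CC[Si](CC)(CC)OS(=O)(=O)C(F)(F)F
Why: Soft enolization and O-silylation of the aldehyde (silyl enol ether formation) should be much faster than enolization of the ester, and the olefin geometry is of no consequence because the carbon concerned becomes an epimerizable α-carbon of the cyclobutanone.

Step 2
Reactants: 2 methyl 4-(triethylsilyloxy)but-3-enoate; 3 methyl 4-chloro-4-oxobutanoate
Product: 5 meso all-trans cyclobutanone dimethyl ester, via ketene 4 (not isolated)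
Conditions: Et3N, MeCN, 80 °C, slow addition of 3; then Et3N, rt (equilibration)
Reagents that add atoms: none
Why: The thermal ketene–enol ether (2+2) cycloaddition should join the ketene carbonyl carbon to the nucleophilic β-carbon of the silyl enol ether (3-silyloxy-2,4-disubstituted pattern), and since both substituted ring carbons are α to the ketone the amine should equilibrate them to the all-trans meso isomer, the thermodynamic one.

Step 3
Reactants: 5 meso all-trans cyclobutanone dimethyl ester; 6 2-methylprop-2-en-1-ol (first equivalent)
Product: 7 meso all-trans cyclobutanone bis(2-methylallyl) ester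
Conditions: Bu2SnO (10 mol %), 6 (10 equiv in all, two of which are taken up), toluene, 110 °C, 4 Å molecular sieves (removal of MeOH)
Reagents that add atoms: 2-methylprop-2-en-1-ol (second equivalent, for the second ester group), C=C(C)CO
Why: Tin-catalysed transesterification under neutral conditions should exchange each of the two methyl esters for one molecule of the olefin-bearing alcohol, driven by removal of two equivalents of methanol, without touching the silyl ether, and the α-centres stay at their equilibrium (all-trans) configuration.

Step 4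
Reactants: 7 meso all-trans cyclobutanone bis(2-methylallyl) ester
Product: 8 bicyclic keto δ-lactone (trans-fused)
Conditions: [Rh(cod)2]BF4 (5 mol %), (R)-DTBM-SEGPHOS (6 mol %), 1,4-dioxane, 60 °C
Reagents that add atoms: none
Why: Monovalent rhodium should insert into one C(=O)–Cα bond of the cyclobutanone (oxidative addition to trivalent rhodium with C–C cleavage), the 1,1-disubstituted olefin of the ester arm on that same α-carbon then inserts so that C-5 is joined to C-10 and the acyl carbon C-8 to C-9, and reductive elimination releases the cyclohexanone and the catalyst, the whole being an isomerization. The closest known reaction type is the rhodium-catalysed intramolecular carboacylation of olefins by cyclobutanones through C–C activation (the "cut and sew" (4+2) coupling), including its enantioselective versions with DTBM-SEGPHOS. The cyclohexanone closes as a formal (4+2) ring expansion of the four-membered ring, and the δ-lactone closes in the fused mode by exo carbometalation of the tethered olefin (six-membered ring). C-10 is the only new stereocentre and should be set by the ring fusion: a chair-like six-membered transition state with the lactone chain anti to the Rh–C-5 bond places C-1 trans to C-4 and the methyl group trans to H-5, while C-5 is transferred with retention and C-6 and C-7 are untouched. The step needs selection between the two enantiotopic C(=O)–C bonds, which the chiral ligand should provide and which fixes the absolute configuration of C-5, C-6, C-7 and C-10 at once; site selectivity follows because only the olefin carried by the rhodium-bound carbon can reach the metal, and the near-planar metallacycle holds the C-6 silyloxy group out of alignment for β-elimination.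

Step 5
Reactants: 8 bicyclic keto δ-lactone
Product: 10 8β-silyl ether δ-lactone, via lithium alkoxide 9 (not isolated)
Conditions: LiBH(s-Bu)3, THF, −78 °C; then t-BuMe2SiOTf, 2,6-lutidine, CH2Cl2, −78 → 0 °C
Reagents that add atoms: tert-butyldimethylsilyl trifluoromethanesulfonate, CC(C)(C)[Si](C)(C)OS(=O)(=O)C(F)(F)F
Why: Reduction with the bulky borohydride (L-Selectride) should occur by equatorial attack on the chair cyclohexanone, away from the axial C-10 methyl group, which sets the axial 8β-oxygen, and silylation of the alkoxide at low temperature forestalls its attack on the neighbouring ester.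

Step 6
Reactants: 10 8β-silyl ether δ-lactone
Product: 12 hydroxy tert-butyl ester, via hydroxy acid 11 (not isolated)
Conditions: LiOH (1.1 equiv), THF/H2O, 0 °C; HCl (1 M) to pH 5; then Cl3CC(=NH)Ot-Bu, CH2Cl2/cyclohexane, rt
Reagents that add atoms: lithium hydroxide, [Li+].[OH-]; tert-butyl 2,2,2-trichloroacetimidate, CC(C)(C)OC(=N)C(Cl)(Cl)Cl
Why: Saponification should take the δ-lactone much faster than the open-chain 2-methylallyl ester, and acid-free tert-butyl esterification with the trichloroacetimidate then fixes C-15 as an ester that resists later transesterification; no stereocentre is involved.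

Step 7
Reactants: 12 hydroxy tert-butyl ester
Product: 13 C-1 aldehyde
Conditions: Dess–Martin periodinane, NaHCO3, CH2Cl2, 0 °C → rt
Reagents that add atoms: none
Why: Dess–Martin oxidation converts the neopentyl primary alcohol into the aldehyde under buffered, non-epimerizing conditions (the aldehyde has no α-hydrogen).

Step 8
Reactants: 13 C-1 aldehyde
Product: 14 vinyl compound
Conditions: Ph3PCH3Br, KN(SiMe3)2, THF, −78 → 0 °C
Reagents that add atoms: methylenetriphenylphosphorane (from methyltriphenylphosphonium bromide), C=P(c1ccccc1)(c1ccccc1)c1ccccc1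
Why: Wittig methylenation of the non-enolizable aldehyde should install the C-1=C-2 vinyl group on the quaternary carbon, the esters being far less electrophilic toward the ylide at low temperature.

Step 9
Reactants: 14 vinyl compound
Product: 16 trans γ-lactone, via hydroxy ester 15 (not isolated)
Conditions: AcOH/THF/H2O (3:1:1), rt; then DBU (0.2 equiv), toluene, 60 °C
Reagents that add atoms: none
Why: Acid should cleave the triethylsilyl ether much faster than the hindered tert-butyldimethylsilyl ether, and base-catalysed intramolecular transesterification (lactonization) then takes the 2-methylallyl ester and not the tert-butyl ester, closing the trans-fused γ-lactone between the equatorial O-6 and the equatorial C-7 side chain without touching a stereocentre.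

Step 10
Reactants: 16 trans γ-lactone
Product: 18 bis(α-methylene) compound, via bis-Mannich base 17 (not isolated)
Conditions: LiN(i-Pr)2 (2.6 equiv), THF/HMPA, −78 °C; CH2=NMe2+ I− (3 equiv), −78 °C → rt; then MeI, MeOH, rt; then NaHCO3 (aq), EtOAc
Reagents that add atoms: N,N-dimethylmethyleneiminium iodide (Eschenmoser's salt), C=[N+](C)C.[I-]
Why: Twofold Eschenmoser methylenation (Mannich alkylation of the lactone and ester enolates, N-methylation, β-elimination) should introduce both exocyclic methylene groups at C-11 and C-4, the only enolizable positions, with no stereocentre created.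

Step 11
Reactants: 18 bis(α-methylene) compound
Product: 19 8β-alcohol
Conditions: HF·pyridine, THF, 0 °C → rt
Reagents that add atoms: none
Why: Fluoride-mediated desilylation under mildly acidic conditions should free the axial 8β-hydroxyl without conjugate addition to the α-methylene carbonyl groups and without loss of the tert-butyl ester.

Step 12
Reactants: 19 8β-alcohol; 20 tiglic acid ((E)-2-methylbut-2-enoic acid)
Product: 22 8β-tiglate tert-butyl ester, via mixed anhydride 21 (not isolated)
Conditions: 2,4,6-Cl3C6H2COCl, Et3N, toluene, rt; then 19, DMAP, 60 °C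
Reagents that add atoms: none
Why: Yamaguchi esterification should acylate the hindered axial hydroxyl through the mixed anhydride with retention at C-8 (the C–O bond is not broken) and with the E geometry of the tiglate preserved.

Step 13
Reactants: 22 8β-tiglate tert-butyl ester
Product: 23 CNP0256928.1
Conditions: CF3CO2H/CH2Cl2 (1:4), 0 °C → rt
Reagents that add atoms: none
Why: Acidolysis of the tert-butyl ester (loss of isobutene) should release the C-15 acid while the tiglate, the α-methylene lactone and the vinyl group stay intact.

## Compound list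

1 | methyl 4-oxobutanoate | COC(=O)CCC=O | starting material
2 | methyl 4-(triethylsilyloxy)but-3-enoate (E/Z mixture) | COC(=O)CC=CO[Si](CC)(CC)CC | intermediate
3 | methyl 4-chloro-4-oxobutanoate | COC(=O)CCC(=O)Cl | starting material
4 | (2-methoxy-2-oxoethyl)ketene (formed in the flask) | COC(=O)CC=C=O | intermediate
5 | dimethyl 2,2'-[2-oxo-4-(triethylsilyloxy)cyclobutane-1,3-diyl]diacetate, meso all-trans isomer (both CH2CO2Me groups cis to each other and trans to OSiEt3) | O=C1[C@@H](CC(=O)OC)[C@H](O[Si](CC)(CC)CC)[C@H]1CC(=O)OC | intermediate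
6 | 2-methylprop-2-en-1-ol | C=C(C)CO | starting material
7 | bis(2-methylprop-2-en-1-yl) 2,2'-[2-oxo-4-(triethylsilyloxy)cyclobutane-1,3-diyl]diacetate, meso all-trans isomer | O=C1[C@@H](CC(=O)OCC(C)=C)[C@H](O[Si](CC)(CC)CC)[C@H]1CC(=O)OCC(C)=C | intermediate
8 | keto δ-lactone: cyclohexanone (C-8 ketone) trans-fused along C-5/C-10 to the δ-lactone C-15(=O)–O–C-1H2; 10β-CH3, 5α-H, 6α-OSiEt3, 7β-CH2CO2CH2C(CH3)=CH2 | O=C1OC[C@]2(C)CC(=O)[C@@H](CC(=O)OCC(C)=C)[C@H](O[Si](CC)(CC)CC)[C@H]2C1 | intermediate
9 | lithium 8β-alkoxide of reduced 8 (formed in the flask) | O=C1OC[C@]2(C)C[C@@H]([O-])[C@@H](CC(=O)OCC(C)=C)[C@H](O[Si](CC)(CC)CC)[C@H]2C1.[Li+] | intermediate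
10 | δ-lactone as 8 with axial 8β-OSi(t-Bu)Me2 in place of the ketone | O=C1OC[C@]2(C)C[C@@H](O[Si](C)(C)C(C)(C)C)[C@@H](CC(=O)OCC(C)=C)[C@H](O[Si](CC)(CC)CC)[C@H]2C1 | intermediate
11 | hydroxy acid: 10α-CH2OH, 10β-CH3, 5β-CH2CO2H, 6α-OSiEt3, 7β-CH2CO2-(2-methylallyl), 8β-OSi(t-Bu)Me2 (formed in the flask) | OC[C@]1(C)C[C@@H](O[Si](C)(C)C(C)(C)C)[C@@H](CC(=O)OCC(C)=C)[C@H](O[Si](CC)(CC)CC)[C@H]1CC(=O)O | intermediate
12 | tert-butyl ester of 11 (5β-CH2CO2t-Bu, 10α-CH2OH) | OC[C@]1(C)C[C@@H](O[Si](C)(C)C(C)(C)C)[C@@H](CC(=O)OCC(C)=C)[C@H](O[Si](CC)(CC)CC)[C@H]1CC(=O)OC(C)(C)C | intermediate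
13 | aldehyde: as 12 with 10α-CHO | O=C[C@]1(C)C[C@@H](O[Si](C)(C)C(C)(C)C)[C@@H](CC(=O)OCC(C)=C)[C@H](O[Si](CC)(CC)CC)[C@H]1CC(=O)OC(C)(C)C | intermediate
14 | vinyl compound: as 12 with 10α-CH=CH2 | C=C[C@]1(C)C[C@@H](O[Si](C)(C)C(C)(C)C)[C@@H](CC(=O)OCC(C)=C)[C@H](O[Si](CC)(CC)CC)[C@H]1CC(=O)OC(C)(C)C | intermediate
15 | 6α-hydroxy ester from 14 (formed in the flask) | C=C[C@]1(C)C[C@@H](O[Si](C)(C)C(C)(C)C)[C@@H](CC(=O)OCC(C)=C)[C@H](O)[C@H]1CC(=O)OC(C)(C)C | intermediate
16 | trans-fused γ-lactone (O-6α to C-12; 7β-C-11), 8β-OSi(t-Bu)Me2, 5β-CH2CO2t-Bu, 10β-CH3, 10α-vinyl | C=C[C@]1(C)C[C@@H](O[Si](C)(C)C(C)(C)C)[C@H]2CC(=O)O[C@@H]2[C@H]1CC(=O)OC(C)(C)C | intermediate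
17 | bis(dimethylaminomethyl) derivative of 16 at C-11 and C-4 (epimer mixture at these two carbons; formed in the flask) | C=C[C@]1(C)C[C@@H](O[Si](C)(C)C(C)(C)C)[C@H]2C(CN(C)C)C(=O)O[C@@H]2[C@H]1C(CN(C)C)C(=O)OC(C)(C)C | intermediate
18 | α-methylene γ-lactone with tert-butyl 2-substituted acrylate at C-5, 8β-OSi(t-Bu)Me2 | C=C[C@]1(C)C[C@@H](O[Si](C)(C)C(C)(C)C)[C@H]2C(=C)C(=O)O[C@@H]2[C@H]1C(=C)C(=O)OC(C)(C)C | intermediate
19 | 8β-alcohol of 18 | C=C[C@]1(C)C[C@@H](O)[C@H]2C(=C)C(=O)O[C@@H]2[C@H]1C(=C)C(=O)OC(C)(C)C | intermediate
20 | tiglic acid, (E)-2-methylbut-2-enoic acid | C/C=C(\C)C(=O)O | starting material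
21 | tiglic 2,4,6-trichlorobenzoic mixed anhydride (formed in the flask) | C/C=C(\C)C(=O)OC(=O)c1c(Cl)cc(Cl)cc1Cl | intermediate
22 | tert-butyl ester of the target (8β-tiglate) | C=C[C@]1(C)C[C@@H](OC(=O)/C(C)=C/C)[C@H]2C(=C)C(=O)O[C@@H]2[C@H]1C(=C)C(=O)OC(C)(C)C | intermediate
23 | CNP0256928.1: 8β-[(E)-2-methylbut-2-enoyloxy]elema-1,3,11(13)-trien-12,6α-olid-15-oic acid (5α-H, 6β-H, 7α-H, 8α-H, 10β-CH3) | C=C[C@]1(C)C[C@@H](OC(=O)/C(C)=C/C)[C@H]2C(=C)C(=O)O[C@@H]2[C@H]1C(=C)C(=O)O | target

## Step count and risks

Total step count: 13. Longest linear sequence: 13 steps (1 → 23).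

The three steps most likely to fail are these.

Step 4. The catalyst may discriminate poorly between the two enantiotopic C(=O)–C bonds, the acyl–rhodium species may lose carbon monoxide before the ester-linked olefin inserts, or the ring may close with the cis fusion. The fallback moves enantiocontrol to an enzyme and site control to the substrate; it sets out from 7 and comes back at 8. One of the two enantiotopic 2-methylallyl esters of 7 would be hydrolysed with an esterase chosen by screening a panel for cleavage of the required arm (phosphate buffer, pH 7) to the half-ester acid F1. F1 keeps a single olefin tether, so carboacylation with an achiral catalyst ([Rh(cod)2]BF4, Ph2P(CH2)4PPh2, dioxane) can only engage the C(=O)–C bond next to that arm and should give the keto δ-lactone acid F2. Esterification of F2 with 6 (EDC·HCl, DMAP, CH2Cl2) returns to 8.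

Step 2. Dimerization of the alkylketene and C-acylation of the silyl enol ether may outrun the cycloaddition. The fallback uses a more electrophilic ketene and a reductive dehalogenation; it sets out from 3 (with 2) and comes back at 5. Acid chloride 3 would be α-chlorinated (N-chlorosuccinimide, HCl cat., SOCl2, 70 °C) to methyl 3-chloro-4-chloro-4-oxobutanoate F3. Et3N in the presence of 2 would generate the alkyl(chloro)ketene F4, whose (2+2) cycloaddition should give the chlorocyclobutanone F5. Zinc dust with NH4Cl in MeOH would remove the chlorine, and equilibration with Et3N gives 5.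

Step 5. The axial alkoxide may close onto the neighbouring 2-methylallyl ester (five-membered lactone to O-8) before it is silylated, or hydride delivery may lose facial selectivity. The fallback avoids a free alkoxide altogether; it sets out from 8 and comes back at 10. Hydrosilylation of the ketone with t-BuMe2SiH and B(C6F5)3 (2 mol %, CH2Cl2, −40 °C) should deliver the silyl ether directly, the bulky hydridoborate again attacking from the equatorial side.

Further compounds
F1 | step 4 | half-ester acid of 7: CH2CO2H on the ring carbon that becomes C-7, CH2CO2-(2-methylallyl) on the one that becomes C-5, all-trans | O=C1[C@@H](CC(=O)O)[C@H](O[Si](CC)(CC)CC)[C@H]1CC(=O)OCC(C)=C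
F2 | step 4 | keto δ-lactone acid: as 8 with 7β-CH2CO2H | O=C1OC[C@]2(C)CC(=O)[C@@H](CC(=O)O)[C@H](O[Si](CC)(CC)CC)[C@H]2C1
F3 | step 2 | methyl 3-chloro-4-chloro-4-oxobutanoate | COC(=O)CC(Cl)C(=O)Cl
F4 | step 2 | chloro(2-methoxy-2-oxoethyl)ketene (formed in the flask) | COC(=O)CC(Cl)=C=O
F5 | step 2 | dimethyl 2,2'-[1-chloro-2-oxo-4-(triethylsilyloxy)cyclobutane-1,3-diyl]diacetate (diastereomer mixture) | COC(=O)CC1C(O[Si](CC)(CC)CC)C(Cl)(CC(=O)OC)C1=O
F0 | step 5 | none | none
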